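Readings and results were generated by integration from invented constants; the scatter is artificial.

**Reading times.** You read this flask at 25 s and again at 8.0 min, and the excess at both times can be reckoned from one ratio taken from the earlier runs.

| flask | left-handed substrate | right-handed substrate | solid reagent | remark | time |
|---|---|---|---|---|---|
| alder | 2.0 × 10⁻⁴ M | 2.0 × 10⁻⁴ M | 0.30 mM | run made earlier |  |
| maple | 2.0 × 10⁻⁴ M | 2.0 × 10⁻⁴ M | 0.45 mM | run made earlier |  |
| birch | 1.0 × 10⁻⁴ M | 1.0 × 10⁻⁴ M | 0.60 mM | run made earlier |  |
| flask | 2.0 × 10⁻⁴ M | 2.0 × 10⁻⁴ M | 0.600 mM |  | 8.0 min |

- alder (time / min: left-handed product / %, right-handed product / %): 2.00: 2.8, 2.2; 4.00: 7.9, 4.3; 6.00: 11.1, 6.6; 8.00: 16.1, 8.1; 10.0: 18.8, 10.2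
- maple (time / min: left-handed product / %, right-handed product / %): 0.833: 1.1, 0.6; 2.50: 5.2, 2.3; 4.00: 7.6, 4.4; 6.00: 12.0, 6.2; 10.0: 18.9, 11.1
- birch (time / min: left-handed product / %, right-handed product / %): 0.833: 1.0, 0.8; 1.33: 2.7, 0.9; 2.50: 4.6, 3.5; 5.00: 11.5, 6.5; 10.0: 21.3, 11.5

(scatter of a reading: 0.5 percentage points)

- excess of left-handed product over right-handed product in the product at 25 s
- excess of left-handed product over right-handed product in the product at 8.0 min
- part of the left-handed substrate and right-handed substrate charged together that has reacted at 8.0 min

- partner is single-handed; left-handed substrate and right-handed substrate are mirror images of each other, charged as a racemate, each of them at the stated concentration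
- solid, in amounts per volume of the solution: solid reagent
- the numbers in the tables scatter by 0.5 percentage points (one standard deviation)
- at the start none of the solid reagent is in solution
- what has gone into achiral form counts as reacted
- an excess is the difference of the two amounts in percent of their sum
- an excess is below zero if the other one leads
- the handed part of partner does not stay in what it makes, so the products of the two hands are mirror images too

**Carried ratio.** Pool the last rows of alder, maple and birch, at 10.0 min, and you get s = 1.80, the left-handed product over the right-handed product in those rows together, which as an excess is 28.5%.

**Two extremes.** In the first version the substrates do not pass into each other, a plain kinetic resolution: the left-handed substrate drains faster and the excess sinks along the run, so the same rows imply a selectivity factor of 2.03 and a starting excess of 33.9%. In the second version the achiral form links the hands so fast that the substrates stay equal, and the excess holds at 28.5% throughout. A passing between the hands flattens that fall, so I expect this flask between these two versions, within the scatter of s. The earliest readings pooled give 25.6%, below 33.9% though with wide scatter, so my own reckoning takes 28.5% at both times. For the reacted part, the products of the alder run, which had 0.30 mM of solid reagent, sum to 24.2% at 8.00 min; my own estimate for this flask is about that much product plus the achiral form, which counts as reacted and which no reading shows, so I can put no figure on the sum.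

**The forecast.** It gives 31% early, above my figure, then 29% late and 25% reacted, the last being product “plus perhaps 1% held as achiral form”.

**The result.** The flask gives 28.0% at 25 s, 27.9% at 8.0 min and 40.2% reacted.

    partner + left-handed substrate → left-handed product (k = 98.0 /M/s)
    partner + right-handed substrate → right-handed product (k = 55.0 /M/s)
    left-handed substrate ⇌ achiral form (K = 0.540, k = 0.120 /s)
    right-handed substrate ⇌ achiral form (K = 0.540, k = 0.120 /s)
    solid reagent ⇌ partner, rate k5*(cs5 - [partner]) while solid is left; crystals form when [partner] > cs5 (solubility = 0.0810 mM, k = 0.00660 /s)
    2 partner → self-condensation product (k = 1200 /M/s)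
    partner → decomposed reagent (k = 0.00320 /s)

In this flask at 8.00 min the products together stand at 24.0% and the achiral form at 16.2%, while the left-handed substrate and achiral form relax, by that step alone and both ways together, with a half-life of 2.03 s, short against 8.0 min. Now take the neighbour flask with 1.5 × 10⁻⁴ M of solid reagent, where 0.076% of that charge remains, solid or dissolved: splitting its 17.6% of product by s gives 11.3% left-handed, and that neighbour holds 11.2%.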